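The route treats the pyranone ring of the isocoumarin as a δ-lactone in disguise. Once C3=C4 is saturated and a carboxyl group is placed on C4, C3 is an aldehyde-derived carbinol carbon, while C4 and C1 are the nucleophilic and electrophilic carbons of a homophthalic anhydride. One amine-promoted annulation therefore forms C3–C4 and O2–C1 and closes that ring. Its precursors are 5-chloro-6,8-bis(methoxymethoxy)isochroman-1,3-dione and a (2E,4E)-dienal already bearing the silylated (2R,3S,5R)-tetrahydrofuran. Oxidative decarboxylation then flattens both new centres and aromatises the ring, and one acid treatment frees the three hydroxyl groups. Chlorine enters before any alkene exists.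

Key step: step 14

Remark on numbering and configuration: the isocoumarin is numbered C1 (C=O), O2, C3 … C8a, and the tetrahydrofuran O1, C2 (dienyl), C3 (OH), C4, C5 (CH3). The target is 2R,3S,5R: the dienyl chain is trans to both OH and CH3, and OH and CH3 are cis. C2 and C3 correspond to C4 and C3 of 2-deoxy-D-ribose. C5 has the α-C-methyl glycoside configuration, so methyl (not hydride) must be the nucleophile at the anomeric carbon.

Assumption: 2-deoxy-D-ribono-1,4-lactone is bought; it is otherwise one Br2/water oxidation away from 2-deoxy-D-ribose.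

**Anhydride branch**

Step 1
Reactants: 1 methyl orsellinate (methyl 2,4-dihydroxy-6-methylbenzoate)
Product: 2 methyl 3-chloro-4,6-dihydroxy-2-methylbenzoate (methyl 5-chloroorsellinate)
Conditions: SO2Cl2 (1.0 equiv), Et2O, 0 °C to rt; recrystallise
Reagents that add atoms: sulfuryl chloride, O=S(=O)(Cl)Cl
Why: Electrophilic aromatic chlorination: C5 of 1 is ortho to the free C4 hydroxyl and para to the chelated C2 hydroxyl and is the site at which orsellinates are known to take up the first chlorine, one equivalent of reagent limits dichlorination, and no oxidisable alkene is present at this stage.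

Step 2
Reactants: 2 methyl 3-chloro-4,6-dihydroxy-2-methylbenzoate
Product: 3 methyl 3-chloro-4,6-bis(methoxymethoxy)-2-methylbenzoate
Conditions: NaH (2.6 equiv), MOMCl (2.6 equiv), DMF, 0 °C to rt
Reagents that add atoms: chloromethyl methyl ether, COCCl
Why: Williamson-type O-alkylation of both phenoxides; NaH is used because the hydroxyl ortho to the ester is hydrogen-bonded, and the resulting acetals are inert to the strong bases, the amine and the lead oxidant that follow.

Step 3
Reactants: 3 methyl 3-chloro-4,6-bis(methoxymethoxy)-2-methylbenzoate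
Product: 5 methyl 3-chloro-2-(2-methoxy-2-oxoethyl)-4,6-bis(methoxymethoxy)benzoate (the dimethyl homophthalate), via benzylic lithium species 4 (not isolated)
Conditions: LiN(iPr)2 (2.3 equiv), THF, −78 °C; (MeO)2CO, −78 to 0 °C; AcOH quench
Reagents that add atoms: dimethyl carbonate, COC(=O)OC
Why: Lateral lithiation of an ortho-toluate followed by Claisen-type C-acylation: the ester-stabilised benzylic anion 4 forms faster than ring metalation at −78 °C and tolerates the neighbouring aryl chloride, and the second equivalent of base stores the product as its enolate so that it is not acylated twice.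

Step 4
Reactants: 5 dimethyl homophthalate
Product: 6 2-(carboxymethyl)-3-chloro-4,6-bis(methoxymethoxy)benzoic acid (the homophthalic acid)
Conditions: KOH (excess), EtOH/H2O, reflux; cold aq. KHSO4 to pH 3, extract
Reagents that add atoms: potassium hydroxide, [K+].[OH-]
Why: Saponification by acyl–oxygen cleavage: the aliphatic ester cleaves quickly and the di-ortho-substituted benzoate yields to excess hot hydroxide, the MOM ethers are base-stable, and brief cold acidification avoids their loss.

Step 5
Reactants: 6 homophthalic acid
Product: 7 5-chloro-6,8-bis(methoxymethoxy)isochroman-1,3-dione (the homophthalic anhydride)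
Conditions: Ac2O (4 equiv), toluene, 80 °C; evaporate, use crude
Reagents that add atoms: none
Why: Cyclodehydration by anhydride exchange with Ac2O, driven by formation of the six-membered cyclic anhydride; without added base C4 is not acetylated, and the weak acid released does not touch the MOM ethers.

**Dienal branch**

Step 6
Reactants: 8 2-deoxy-D-ribono-1,4-lactone, (4S,5R)-4-hydroxy-5-(hydroxymethyl)oxolan-2-one
Product: 9 (4S,5R)-4-(tert-butyldimethylsilyloxy)-5-[(tert-butyldimethylsilyloxy)methyl]oxolan-2-one
Conditions: TBSCl (2.5 equiv), imidazole (5 equiv), DMF, rt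
Reagents that add atoms: tert-butyldimethylsilyl chloride, CC(C)(C)[Si](C)(C)Cl
Why: Imidazole-promoted silylation of both hydroxyl groups without touching a stereocentre; one protecting group serves both positions because the primary ether can later be removed selectively.

Step 7
Reactants: 9 bis-silylated lactone
Product: 11 1-O-acetyl-3,5-bis-O-(tert-butyldimethylsilyl)-2-deoxy-D-ribofuranose (anomeric mixture), via aluminium hemiacetal 10 (not isolated)
Conditions: iBu2AlH (1.1 equiv), CH2Cl2, −78 °C; then pyridine, DMAP, Ac2O, −78 to −20 °C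
Reagents that add atoms: acetic anhydride, CC(=O)OC(C)=O
Why: Reductive acetylation of a lactone: iBu2AlH stops at the tetrahedral aluminium hemiacetal 10 at −78 °C, which is acetylated in situ before it can open, and the mixture at the anomeric carbon is irrelevant because that centre is ionised in step 8.

Step 8
Reactants: 11 anomeric acetate
Product: 13 (2R,3S,5R)-3-(tert-butyldimethylsilyloxy)-2-[(tert-butyldimethylsilyloxy)methyl]-5-methyltetrahydrofuran, via oxocarbenium ion 12 (not isolated)
Conditions: AlMe3 (3 equiv), CH2Cl2, −78 to −20 °C; aq. potassium sodium tartrate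
Reagents that add atoms: trimethylaluminium, C[Al](C)C
Why: Organoaluminium C-glycosylation of an anomeric acetate: AlMe3 ionises the acetate and transfers methyl to cation 12, which should react through the envelope with the C3 silyloxy group pseudoaxial by inside attack, so that methyl enters cis to the C3 oxygen and trans to the C2 side chain (both preferences reinforce each other) and sets C5 as R, the minor epimer being removable by chromatography here or at 14.

Step 9
Reactants: 13 bis-silyl ether
Product: 14 [(2R,3S,5R)-3-(tert-butyldimethylsilyloxy)-5-methyltetrahydrofuran-2-yl]methanol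
Conditions: TFA/H2O/THF (1:1:4), 0 °C
Reagents that add atoms: none
Why: Sterically differentiated acid hydrolysis of silyl ethers: the primary TBS ether hydrolyses much faster than the hindered secondary one in cold aqueous TFA, the standard selectivity of bis-silylated 2-deoxyribofuranosides.

Step 10
Reactants: 14 primary alcohol
Product: 15 (2S,3S,5R)-3-(tert-butyldimethylsilyloxy)-5-methyltetrahydrofuran-2-carbaldehyde
Conditions: Dess–Martin periodinane (1.3 equiv), CH2Cl2, 0 °C to rt; use crude at once
Reagents that add atoms: none
Why: Dess–Martin oxidation under non-basic conditions gives the α-alkoxy aldehyde without enolisation, so C2 is not epimerised and the β-silyloxy group is not eliminated (the descriptor S at C2 is only a change of priorities).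

Step 11
Reactants: 15 aldehyde; 16 triethyl 4-phosphonocrotonate
Product: 18 ethyl (2E,4E)-5-[(2R,3S,5R)-3-(tert-butyldimethylsilyloxy)-5-methyltetrahydrofuran-2-yl]penta-2,4-dienoate, via lithiated phosphonate 17 (not isolated)
Conditions: 16 (1.4 equiv), LiN(SiMe3)2 (1.35 equiv), THF, −78 °C; then 15, −78 to 0 °C
Reagents that add atoms: none
Why: Vinylogous Horner–Wadsworth–Emmons olefination: the stabilised anion 17 reacts at its α-carbon, reversible addition favours the E-alkene while the existing E double bond is retained, and the weakly basic anion at low temperature spares the C2 centre of the aldehyde.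

Step 12
Reactants: 18 dienoate
Product: 19 (2E,4E)-5-[(2R,3S,5R)-3-(tert-butyldimethylsilyloxy)-5-methyltetrahydrofuran-2-yl]penta-2,4-dien-1-ol
Conditions: iBu2AlH (2.5 equiv), CH2Cl2, −78 °C; aq. potassium sodium tartrate
Reagents that add atoms: none
Why: 1,2-Reduction of a conjugated ester by two hydride transfers from iBu2AlH at low temperature, which leaves the diene and the silyl ether untouched.

Step 13
Reactants: 19 dienol
Product: 20 (2E,4E)-5-[(2R,3S,5R)-3-(tert-butyldimethylsilyloxy)-5-methyltetrahydrofuran-2-yl]penta-2,4-dienal
Conditions: MnO2 (20 equiv), CH2Cl2, rt; filter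
Reagents that add atoms: none
Why: Chemoselective heterogeneous MnO2 oxidation of a dienylic alcohol under neutral conditions, which keeps the E,E geometry and the silyl ether.

**Union and end game**

Step 14
Reactants: 7 homophthalic anhydride (1.3 equiv); 20 dienal
Product: 22 5-chloro-3-{(1E,3E)-4-[(2R,3S,5R)-3-(tert-butyldimethylsilyloxy)-5-methyltetrahydrofuran-2-yl]buta-1,3-dienyl}-6,8-bis(methoxymethoxy)-1-oxoisochroman-4-carboxylic acid (mixture at lactone C3 and C4), via aldol adduct 21 (not isolated)
Conditions: DMAP (1.0 equiv, added last and slowly), CH2Cl2, −20 °C to rt; cold aq. citric acid wash; use crude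
Reagents that add atoms: none
Why: DMAP deprotonates 7 at C4, which is benzylic and α to the aliphatic carbonyl; the enolate adds through C4 to the aldehyde carbon of 20 to give aldolate 21, whose oxygen attacks the aryl-bound carbonyl C1 and expels the aliphatic carboxylate, so that C3–C4 and O2–C1 form and the acid stays on C4. The closest known reaction type is the amine-promoted formal [4+2] annulation of homophthalic anhydrides with aldehydes (the oxygen counterpart of the Castagnoli–Cushman reaction), established for aromatic, aliphatic and cinnamaldehyde-type partners. The lactone ring closes by 6-exo-trig acyl transfer, and attack on the other carbonyl would give a β-lactone and is not competitive. C3 and C4 arise as a cis/trans mixture, each doubled by the remote tetrahydrofuran centres, and no control element is provided or required because both carbons become sp2 in step 15. The step needs 1,2- rather than 1,4- or 1,6-addition: conjugate adducts of this stabilised enolate can revert, whereas only the 1,2-adduct is drained by lactonisation. Adding the base last to a cold mixture holding excess 7 limits anhydride self-condensation, and the carboxylate that forms lowers the acidity of C4–H, which together with the weak base disfavours E1cB reopening of the lactone and deprotonation at tetrahydrofuran C2.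

Step 15
Reactants: 22 dihydroisocoumarin-4-carboxylic acid
Product: 23 5-chloro-3-{(1E,3E)-4-[(2R,3S,5R)-3-(tert-butyldimethylsilyloxy)-5-methyltetrahydrofuran-2-yl]buta-1,3-dienyl}-6,8-bis(methoxymethoxy)-1H-isochromen-1-one
Conditions: Pb(OAc)4 (1.3 equiv, portionwise), Cu(OAc)2 (0.2 equiv), pyridine (2 equiv), degassed benzene, 80 °C, argon, dark
Reagents that add atoms: none
Why: Kochi oxidative decarboxylation: the carboxylate of tetravalent lead fragments with loss of CO2 to a benzylic C4 radical that divalent copper oxidises with loss of the only β-hydrogen (C3–H), so the regiochemistry is unambiguous, all diastereomers converge, the new C3=C4 bond gains conjugation with arene, ring oxygen and diene, and the protected phenols and silyl ether are inert to the oxidant.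

Step 16
Reactants: 23 protected isocoumarin
Product: 24 5-chloro-6,8-dihydroxy-3-{(1E,3E)-4-[(2R,3S,5R)-3-hydroxy-5-methyltetrahydrofuran-2-yl]buta-1,3-dienyl}-1H-isochromen-1-one (target)
Conditions: HCl (1.25 M in MeOH), 0 to 35 °C
Reagents that add atoms: none
Why: Acid-catalysed acetal exchange of both aryl MOM ethers and methanolysis of the secondary TBS ether in one operation; lactone, aryl chloride and E,E-diene are inert to dilute methanolic HCl, and ionisation of the dienylic C2–O1 bond is disfavoured by the adjacent C3 oxygen and the electron-poor pyranone terminus, so the three stereocentres stay as set.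

**Compound list**

1 | methyl orsellinate | COC(=O)c1c(C)cc(O)cc1O | starting material
2 | methyl 3-chloro-4,6-dihydroxy-2-methylbenzoate | COC(=O)c1c(C)c(Cl)c(O)cc1O | intermediate
3 | methyl 3-chloro-4,6-bis(methoxymethoxy)-2-methylbenzoate | COC(=O)c1c(C)c(Cl)c(OCOC)cc1OCOC | intermediate
4 | benzylic lithium species of 3 (not isolated) | [Li]Cc1c(Cl)c(OCOC)cc(OCOC)c1C(=O)OC | intermediate
5 | methyl 3-chloro-2-(2-methoxy-2-oxoethyl)-4,6-bis(methoxymethoxy)benzoate | COC(=O)Cc1c(Cl)c(OCOC)cc(OCOC)c1C(=O)OC | intermediate
6 | 2-(carboxymethyl)-3-chloro-4,6-bis(methoxymethoxy)benzoic acid | OC(=O)Cc1c(Cl)c(OCOC)cc(OCOC)c1C(=O)O | intermediate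
7 | 5-chloro-6,8-bis(methoxymethoxy)isochroman-1,3-dione | O=C1Cc2c(Cl)c(OCOC)cc(OCOC)c2C(=O)O1 | intermediate
8 | 2-deoxy-D-ribono-1,4-lactone | O=C1C[C@H](O)[C@@H](CO)O1 | starting material
9 | 3,5-bis-O-TBS-2-deoxy-D-ribono-1,4-lactone | O=C1C[C@H](O[Si](C)(C)C(C)(C)C)[C@@H](CO[Si](C)(C)C(C)(C)C)O1 | intermediate
10 | diisobutylaluminium hemiacetal of 9 (not isolated) | CC(C)C[Al](CC(C)C)OC1C[C@H](O[Si](C)(C)C(C)(C)C)[C@@H](CO[Si](C)(C)C(C)(C)C)O1 | intermediate
11 | 1-O-acetyl-3,5-bis-O-TBS-2-deoxy-D-ribofuranose (anomers) | CC(=O)OC1C[C@H](O[Si](C)(C)C(C)(C)C)[C@@H](CO[Si](C)(C)C(C)(C)C)O1 | intermediate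
12 | 3,5-bis-O-TBS-2-deoxyribofuranosyl oxocarbenium ion (not isolated) | [O+]1=CC[C@H](O[Si](C)(C)C(C)(C)C)[C@H]1CO[Si](C)(C)C(C)(C)C | intermediate
13 | (2R,3S,5R)-3-(TBSO)-2-(TBSOCH2)-5-methyltetrahydrofuran | C[C@@H]1C[C@H](O[Si](C)(C)C(C)(C)C)[C@@H](CO[Si](C)(C)C(C)(C)C)O1 | intermediate
14 | [(2R,3S,5R)-3-(TBSO)-5-methyltetrahydrofuran-2-yl]methanol | C[C@@H]1C[C@H](O[Si](C)(C)C(C)(C)C)[C@@H](CO)O1 | intermediate
15 | (2S,3S,5R)-3-(TBSO)-5-methyltetrahydrofuran-2-carbaldehyde | C[C@@H]1C[C@H](O[Si](C)(C)C(C)(C)C)[C@@H](C=O)O1 | intermediate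
16 | triethyl 4-phosphonocrotonate | CCOC(=O)/C=C/CP(=O)(OCC)OCC | starting material
17 | lithiated triethyl 4-phosphonocrotonate (not isolated) | CCOC(=O)/C=C/C([Li])P(=O)(OCC)OCC | intermediate
18 | ethyl (2E,4E)-5-[(2R,3S,5R)-3-(TBSO)-5-methyltetrahydrofuran-2-yl]penta-2,4-dienoate | C[C@@H]1C[C@H](O[Si](C)(C)C(C)(C)C)[C@@H](/C=C/C=C/C(=O)OCC)O1 | intermediate
19 | (2E,4E)-dienol | C[C@@H]1C[C@H](O[Si](C)(C)C(C)(C)C)[C@@H](/C=C/C=C/CO)O1 | intermediate
20 | (2E,4E)-dienal | C[C@@H]1C[C@H](O[Si](C)(C)C(C)(C)C)[C@@H](/C=C/C=C/C=O)O1 | intermediate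
21 | aldol adduct, 4-(1-hydroxydienyl)isochroman-1,3-dione (not isolated) | C[C@@H]1C[C@H](O[Si](C)(C)C(C)(C)C)[C@@H](/C=C/C=C/C(O)C2C(=O)OC(=O)c3c(OCOC)cc(OCOC)c(Cl)c23)O1 | intermediate
22 | 3-dienyl-3,4-dihydroisocoumarin-4-carboxylic acid (mixture at C3, C4) | C[C@@H]1C[C@H](O[Si](C)(C)C(C)(C)C)[C@@H](/C=C/C=C/C2OC(=O)c3c(OCOC)cc(OCOC)c(Cl)c3C2C(=O)O)O1 | intermediate
23 | protected isocoumarin | C[C@@H]1C[C@H](O[Si](C)(C)C(C)(C)C)[C@@H](/C=C/C=C/c2cc3c(Cl)c(OCOC)cc(OCOC)c3c(=O)o2)O1 | intermediate
24 | CNP0086741.2 | C[C@@H]1C[C@H](O)[C@@H](/C=C/C=C/c2cc3c(Cl)c(O)cc(O)c3c(=O)o2)O1 | target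

Total step count: 16.
Longest linear sequence: 11 steps (steps 6–16, from 8). The anhydride branch contributes 5 steps before the union.

**Steps most likely to fail**

**1. Step 14.**
- What may go wrong: conjugate addition of the enolate, or self-condensation of the anhydride.
- What may go wrong: slow acyl transfer to the electron-rich, ortho-substituted C1 carbonyl, followed by dehydration of the aldol.
- What may go wrong: base-induced reopening of the lactone by β-elimination.
- Fallback: it sets out from 3 and 18 and comes back at 23, bringing C3 in at the ketone oxidation level so that no aromatisation is needed.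
- Ester 18 is treated with MeNH(OMe)·HCl and iPrMgCl (THF, −20 °C) to give the Weinreb dienamide F1.
- Anion 4, generated from 3 as in step 3, is acylated by F1. The addition is held at the chelated tetrahedral stage until work-up, a known acylation of toluate anions with unsaturated amides of this type, and gives the keto ester F2.
- DBU in warm toluene then drives enol-lactonisation of F2 onto the neighbouring methyl ester and gives 23.

**2. Step 15.**
- What may go wrong: attack of the oxidant on the diene, intermolecular addition of the benzylic radical to a diene, or capture of the oxidised C4 centre by acetate instead of proton loss.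
- Fallback: it sets out from 22 and comes back at 23, replacing metal oxidation by a radical chain and a thermal elimination.
- Acid 22 is coupled with 2-mercaptopyridine N-oxide (DCC, CH2Cl2, 0 °C, dark) to give the Barton ester F3.
- Visible-light irradiation at 0 °C starts the Barton decarboxylation. The C4 radical is captured at the thiocarbonyl sulfur of a further ester molecule, preferentially anti to the C3 substituent, giving the 4-(2-pyridylthio) lactone F4.
- mCPBA (1 equiv, CH2Cl2, −78 °C) oxidises sulfur far faster than the diene and gives the sulfoxide F5.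
- Syn elimination of F5 with C3–H in warm toluene gives 23.

**3. Step 8.**
- What may go wrong: poor facial selectivity of methyl transfer, or proton loss from the cation with glycal formation.
- Fallback: it sets out from 9 and comes back at 13, making the C5–O1 bond instead of the C5–CH3 bond.
- Lactone 9 is reduced with iBu2AlH (CH2Cl2, −78 °C) to the lactol F6.
- Wittig methylenation (Ph3PCH3Br, KN(SiMe3)2, THF, 0 °C) opens F6 to the alkenol F7, in which only the future ring oxygen is free.
- A Mukaiyama-type aerobic oxidative cyclisation with reductive termination then closes the ring 5-exo. Conditions: bis(4,4,4-trifluoro-1-phenylbutane-1,3-dionato)cobalt, a complex of divalent cobalt; O2; γ-terpinene; toluene; 70 °C.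
- The primary radical takes hydrogen from γ-terpinene and becomes the methyl group.
- This reaction type is known for 2,5-trans and 2,4-cis selectivity, and both preferences lead to 13.

**Further compounds**

F1 | step 14 | Weinreb dienamide, (2E,4E)-N-methoxy-N-methyl-5-[(2R,3S,5R)-3-(TBSO)-5-methyltetrahydrofuran-2-yl]penta-2,4-dienamide | C[C@@H]1C[C@H](O[Si](C)(C)C(C)(C)C)[C@@H](/C=C/C=C/C(=O)N(C)OC)O1
F2 | step 14 | keto ester, methyl 3-chloro-4,6-bis(methoxymethoxy)-2-{(3E,5E)-2-oxo-6-[(2R,3S,5R)-3-(TBSO)-5-methyltetrahydrofuran-2-yl]hexa-3,5-dienyl}benzoate | C[C@@H]1C[C@H](O[Si](C)(C)C(C)(C)C)[C@@H](/C=C/C=C/C(=O)Cc2c(Cl)c(OCOC)cc(OCOC)c2C(=O)OC)O1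
F3 | step 15 | Barton ester, 2-thioxopyridin-1(2H)-yl ester of 22 | C[C@@H]1C[C@H](O[Si](C)(C)C(C)(C)C)[C@@H](/C=C/C=C/C2OC(=O)c3c(OCOC)cc(OCOC)c(Cl)c3C2C(=O)On4ccccc4=S)O1
F4 | step 15 | 4-(2-pyridylthio) lactone | C[C@@H]1C[C@H](O[Si](C)(C)C(C)(C)C)[C@@H](/C=C/C=C/C2OC(=O)c3c(OCOC)cc(OCOC)c(Cl)c3C2Sc4ccccn4)O1
F5 | step 15 | sulfoxide of F4 | C[C@@H]1C[C@H](O[Si](C)(C)C(C)(C)C)[C@@H](/C=C/C=C/C2OC(=O)c3c(OCOC)cc(OCOC)c(Cl)c3C2S(=O)c4ccccn4)O1
F6 | step 8 | lactol, 3,5-bis-O-TBS-2-deoxy-D-ribofuranose | OC1C[C@H](O[Si](C)(C)C(C)(C)C)[C@@H](CO[Si](C)(C)C(C)(C)C)O1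
F7 | step 8 | alkenol, (2R,3S)-1,3-bis(tert-butyldimethylsilyloxy)hex-5-en-2-ol | C=CC[C@H](O[Si](C)(C)C(C)(C)C)[C@@H](CO[Si](C)(C)C(C)(C)C)O
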